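The cyclopentane (ring A) is assembled from a three-carbon unit (its two vicinal quaternary carbons and the CH2 beside the one bearing the CH2C(=O) arm) and a two-carbon unit (the other two ring CH2 groups). One flask joins them: the carbon that becomes the acyl-bearing quaternary centre, an enolate carbon because of that acyl group, adds to vinyltriphenylphosphonium bromide, and the ylide so formed olefinates a formyl group, unmasked in situ, on the neighbouring quaternary carbon (Schweizer-type (3+2) annulation). The precursor is a cis-fused bicyclic lactone acetal from an enantioselective Ireland–Claisen rearrangement; its convex face sets the second centre. The δ-lactone obtained then releases both carbonyl arms for the two side chains.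

Key step: step 5

Assumption: the (R,R)-configured boron controller of step 3 is taken to deliver the (3S)-acid 7; should the sense of induction be the opposite, its (S,S)-antipode is used and nothing else changes.

Step 1
Reactants: 1 tert-butyl(but-3-yn-1-yloxy)dimethylsilane
Product: 3 (2E)-5-{[tert-butyl(dimethyl)silyl]oxy}-3-methylpent-2-en-1-ol, via alkenylalane 2 (not isolated)
Conditions: Me3Al, Cp2ZrCl2 (0.25 equiv), CH2Cl2, 0 → 23 °C; n-BuLi, THF, −78 °C; (CH2O)n, −78 → 23 °C; aq HCl
Reagents that add atoms: trimethylaluminium C[Al](C)C; paraformaldehyde (as formaldehyde) C=O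
Why: Zirconium-catalysed syn-carboalumination (Negishi carboalumination) places methyl on the internal alkyne carbon and aluminium on the terminal one, and the derived alanate is hydroxymethylated with retention, which should fix the (E)-trisubstituted alkene.

Step 2
Reactants: 3 (2E)-5-{[tert-butyl(dimethyl)silyl]oxy}-3-methylpent-2-en-1-ol; 4 propanoyl chloride
Product: 5 (2E)-5-{[tert-butyl(dimethyl)silyl]oxy}-3-methylpent-2-en-1-yl propanoate
Conditions: pyridine, DMAP (cat.), CH2Cl2, 0 °C
Reagents that add atoms: none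
Why: Acylation of the primary allylic alcohol by the acid chloride (nucleophilic acyl substitution) should be routine.

Step 3
Reactants: 5 (2E)-5-{[tert-butyl(dimethyl)silyl]oxy}-3-methylpent-2-en-1-yl propanoate
Product: 7 (3S)-5-{[tert-butyl(dimethyl)silyl]oxy}-3-ethenyl-2,3-dimethylpentanoic acid (configuration at C-2 immaterial), via boron enolate 6 (not isolated)
Conditions: (R,R)-N,N′-bis{[3,5-bis(trifluoromethyl)phenyl]sulfonyl}-1,2-diphenylethane-1,2-diamine, BBr3, CH2Cl2, 23 °C (gives the bromoborane); 5, Et3N, toluene/hexane, −78 → 4 °C; aq work-up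
Reagents that add atoms: none
Why: Soft enolisation gives boron ketene acetal 6, which should rearrange through a chair [3,3] transition state (enantioselective Ireland–Claisen rearrangement); the C2-symmetric diazaborolidine blocks one enolate face and so selects one face of the (E)-trisubstituted allyl terminus, setting the quaternary C-3, while the C-2 configuration is erased in step 5.

Step 4
Reactants: 7 (3S)-5-{[tert-butyl(dimethyl)silyl]oxy}-3-ethenyl-2,3-dimethylpentanoic acid
Product: 9 (3aR,6aS)-3,3a-dimethyltetrahydrofuro[2,3-b]furan-2(3H)-one (cis-fused; C-3 epimers), via formyl acid 8 (not isolated)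
Conditions: O3, CH2Cl2, −78 °C; PPh3; then HF (48% aq), MeCN, 23 °C
Reagents that add atoms: ozone [O-][O+]=O
Why: Ozonolysis of the vinyl group gives formyl acid 8, and acid-mediated desilylation lets the hydroxyl and carboxyl groups close on the formyl carbon (acetalisation/lactonisation), the cis-fused bicycle being the only strain-free outcome so that the acetal carbon follows the quaternary centre.

Step 5
Reactants: 9 (3aR,6aS)-3,3a-dimethyltetrahydrofuro[2,3-b]furan-2(3H)-one; 10 ethenyl(triphenyl)phosphonium bromide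
Product: 13 (4aS,7aR)-4a,7a-dimethyl-4,4a,7,7a-tetrahydrocyclopenta[c]pyran-1(3H)-one, via ylide 11 (not isolated), via hydroxy acid 12 (not isolated)
Conditions: LiN(i-Pr)2, THF, −78 °C; 10 (1.3 equiv), −78 → 0 °C; KOt-Bu, H2O (1.5 equiv), 0 → 23 °C; 2 M HCl, 23 °C
Reagents that add atoms: water O
Why: The lithium enolate of 9 adds through its α-carbon to the CH2 terminus of 10 (conjugate addition) to give β-ylide 11; hydroxide then opens the lactone acetal and unveils the formyl group on the neighbouring quaternary carbon, which the ylide olefinates intramolecularly (Wittig), and acidification relactonises 12 through its primary hydroxyl to 13. The closest known reaction is the Schweizer-type cyclopentene annulation of a carbanion carrying a γ-carbonyl group with vinyltriphenylphosphonium bromide, and conjugate addition of lithium enolates to this salt is itself known. The cyclopentene closes by 5-exo-trig attack of the ylide carbon on the aldehyde carbon followed by cycloreversion of the oxaphosphetane, and the δ-lactone by 6-exo-trig acyl substitution. The new quaternary centre is fixed in the conjugate addition: 10 should approach the bowl-shaped cis-fused bicyclic enolate on its convex face, anti to the tetrahydrofuran ring and syn to the angular methyl, which after ring closure places the two methyl groups cis. The step needs C- over O-alkylation, convex-face attack and olefination faster than ylide hydrolysis; the soft unsubstituted acceptor, the rigid bicycle and the intramolecular five-ring closure should secure them.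

Step 6
Reactants: 13 (4aS,7aR)-4a,7a-dimethyl-4,4a,7,7a-tetrahydrocyclopenta[c]pyran-1(3H)-one
Product: 14 (4aR,7aR)-4a,7a-dimethylhexahydrocyclopenta[c]pyran-1(3H)-one
Conditions: H2 (1 atm), 10% Pd/C, EtOAc, 23 °C
Reagents that add atoms: none
Why: Heterogeneous hydrogenation of the cis-disubstituted cyclopentene should leave the lactone untouched and creates no stereocentre.

Step 7
Reactants: 15 trimethyl[(2-methylbut-3-yn-2-yl)oxy]silane
Product: 17 {[(3E)-4-iodo-2-methylbut-3-en-2-yl]oxy}(trimethyl)silane, via alkenylzirconocene 16 (not isolated)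
Conditions: Cp2Zr(H)Cl, THF, 23 °C; I2, 0 °C
Reagents that add atoms: iodine II
Why: Hydrozirconation adds H–Zr syn with zirconium on the terminal carbon, and iodinolysis of the C–Zr bond with retention should give the (E)-vinyl iodide.

Step 8
Reactants: 17 {[(3E)-4-iodo-2-methylbut-3-en-2-yl]oxy}(trimethyl)silane; 14 (4aR,7aR)-4a,7a-dimethylhexahydrocyclopenta[c]pyran-1(3H)-one
Product: 19 (2E)-1-[(1R,2R)-2-(2-hydroxyethyl)-1,2-dimethylcyclopentyl]-4-methyl-4-[(trimethylsilyl)oxy]pent-2-en-1-one, via vinyllithium 18 (not isolated)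
Conditions: 17, t-BuLi (2 equiv), Et2O, −78 °C; then 14, −78 → −40 °C; aq NH4Cl
Reagents that add atoms: none
Why: Iodine–lithium exchange with retention gives vinyllithium 18, which should add once to the hindered lactone carbonyl (acyl substitution), the lithium hemiketal alkoxide persisting until the quench so that the δ-hydroxy (E)-enone results.

Step 9
Reactants: 19 (2E)-1-[(1R,2R)-2-(2-hydroxyethyl)-1,2-dimethylcyclopentyl]-4-methyl-4-[(trimethylsilyl)oxy]pent-2-en-1-one
Product: 20 {(1R,2R)-1,2-dimethyl-2-[(2E)-4-methyl-4-(trimethylsilyloxy)pent-2-enoyl]cyclopentyl}acetaldehyde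
Conditions: Dess–Martin periodinane, NaHCO3, CH2Cl2, 0 → 23 °C
Reagents that add atoms: none
Why: Dess–Martin oxidation should convert the primary alcohol into the aldehyde under buffered conditions, the enone and the silyl ether being inert.

Step 10
Reactants: 21 4-methoxy-2-methylphenol
Product: 22 2-bromo-4-methoxy-6-methylphenol
Conditions: NBS, MeCN, 0 °C
Reagents that add atoms: N-bromosuccinimide BrN1C(=O)CCC1=O
Why: Electrophilic aromatic bromination should occur ortho to the free hydroxyl, the strongest director, at its only free ortho position since the para position carries the methoxy group.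

Step 11
Reactants: 22 2-bromo-4-methoxy-6-methylphenol
Product: 23 1-bromo-2,5-dimethoxy-3-methylbenzene
Conditions: MeI, K2CO3, acetone, 56 °C
Reagents that add atoms: iodomethane CI
Why: Williamson O-methylation of the phenoxide should be routine.

Step 12
Reactants: 23 1-bromo-2,5-dimethoxy-3-methylbenzene
Product: 25 2-(2,5-dimethoxy-3-methylphenyl)ethan-1-ol, via aryllithium 24 (not isolated)
Conditions: n-BuLi, THF, −78 °C; oxirane, −78 → 23 °C; aq NH4Cl
Reagents that add atoms: oxirane C1CO1
Why: Bromine–lithium exchange gives aryllithium 24, which should open oxirane by SN2 attack to the 2-arylethanol.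

Step 13
Reactants: 25 2-(2,5-dimethoxy-3-methylphenyl)ethan-1-ol
Product: 26 (2,5-dimethoxy-3-methylphenyl)acetaldehyde
Conditions: Dess–Martin periodinane, NaHCO3, CH2Cl2, 0 °C
Reagents that add atoms: none
Why: Dess–Martin oxidation should stop cleanly at the sensitive arylacetaldehyde, which is used at once.

Step 14
Reactants: 26 (2,5-dimethoxy-3-methylphenyl)acetaldehyde; 27 methyl 2-[bis(2,2,2-trifluoroethoxy)phosphoryl]propanoate
Product: 28 methyl (2Z)-4-(2,5-dimethoxy-3-methylphenyl)-2-methylbut-2-enoate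
Conditions: 27, KN(SiMe3)2, 18-crown-6, THF, −78 °C; then 26
Reagents that add atoms: none
Why: In the Still–Gennari olefination the electron-poor bis(trifluoroethyl) phosphonate under dissociating conditions should collapse kinetically to the (Z)-trisubstituted enoate, which sets the side-chain alkene geometry.

Step 15
Reactants: 28 methyl (2Z)-4-(2,5-dimethoxy-3-methylphenyl)-2-methylbut-2-enoate
Product: 29 (2Z)-4-(2,5-dimethoxy-3-methylphenyl)-2-methylbut-2-en-1-ol
Conditions: i-Bu2AlH, CH2Cl2, −78 °C; aq potassium sodium tartrate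
Reagents that add atoms: none
Why: 1,2-Reduction of the enoate by i-Bu2AlH should give the allylic alcohol with the (Z)-geometry intact.

Step 16
Reactants: 29 (2Z)-4-(2,5-dimethoxy-3-methylphenyl)-2-methylbut-2-en-1-ol
Product: 30 1-[(2Z)-4-chloro-3-methylbut-2-en-1-yl]-2,5-dimethoxy-3-methylbenzene
Conditions: MsCl, LiCl, 2,4,6-collidine, DMF, 0 °C
Reagents that add atoms: lithium chloride [Li+].[Cl-]
Why: Mesylation and in situ chloride displacement (SN2 at the primary allylic carbon) should give the chloride without allylic transposition or loss of geometry.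

Step 17
Reactants: 30 1-[(2Z)-4-chloro-3-methylbut-2-en-1-yl]-2,5-dimethoxy-3-methylbenzene; 20 {(1R,2R)-1,2-dimethyl-2-[(2E)-4-methyl-4-(trimethylsilyloxy)pent-2-enoyl]cyclopentyl}acetaldehyde
Product: 32 (2E)-1-{(1R,2R)-2-[(4Z)-6-(2,5-dimethoxy-3-methylphenyl)-2-hydroxy-4-methylhex-4-en-1-yl]-1,2-dimethylcyclopentyl}-4-methyl-4-[(trimethylsilyl)oxy]pent-2-en-1-one (carbinol epimers), via allylbarium chloride 31 (not isolated)
Conditions: BaI2, lithium biphenylide, THF, 23 °C (activated zerovalent barium); 30, −78 °C; then 20, −78 °C; aq NH4Cl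
Reagents that add atoms: none
Why: Allylbarium reagents formed at −78 °C keep their double-bond geometry and add to carbonyl groups through the unsubstituted α-carbon, so the aldehyde, far more reactive than the doubly hindered enone, should give the homoallylic alcohol with the (Z)-alkene intact (carbonyl allylation; the new carbinol centre is removed in step 18).

Step 18
Reactants: 32 (2E)-1-{(1R,2R)-2-[(4Z)-6-(2,5-dimethoxy-3-methylphenyl)-2-hydroxy-4-methylhex-4-en-1-yl]-1,2-dimethylcyclopentyl}-4-methyl-4-[(trimethylsilyl)oxy]pent-2-en-1-one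
Product: 33 (4Z)-6-(2,5-dimethoxy-3-methylphenyl)-1-{(1R,2R)-1,2-dimethyl-2-[(2E)-4-methyl-4-(trimethylsilyloxy)pent-2-enoyl]cyclopentyl}-4-methylhex-4-en-2-one
Conditions: Dess–Martin periodinane, pyridine, CH2Cl2, 0 °C
Reagents that add atoms: none
Why: Buffered Dess–Martin oxidation of the homoallylic alcohol should give the β,γ-unsaturated ketone without migration of the double bond into conjugation.

Step 19
Reactants: 33 (4Z)-6-(2,5-dimethoxy-3-methylphenyl)-1-{(1R,2R)-1,2-dimethyl-2-[(2E)-4-methyl-4-(trimethylsilyloxy)pent-2-enoyl]cyclopentyl}-4-methylhex-4-en-2-one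
Product: 35 (4Z)-6-(2,5-dihydroxy-3-methylphenyl)-1-{(1R,2R)-2-[(2E)-4-hydroxy-4-methylpent-2-enoyl]-1,2-dimethylcyclopentyl}-4-methylhex-4-en-2-one (target), via quinone 34 (not isolated)
Conditions: (NH4)2Ce(NO3)6, MeCN/H2O, 0 °C; then Na2S2O4 (aq), EtOAc, 23 °C
Reagents that add atoms: water O
Why: Tetravalent cerium should oxidise the 1,4-dimethoxyarene to the quinone (oxidative demethylation) while the acidic aqueous medium hydrolyses the tertiary trimethylsilyl ether, and dithionite then reduces quinone 34 to the hydroquinone without touching the enone or the alkenes.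

Compound list
1 | tert-butyl(but-3-yn-1-yloxy)dimethylsilane | C#CCCO[Si](C)(C)C(C)(C)C | starting material
2 | [(1E)-4-{[tert-butyl(dimethyl)silyl]oxy}-2-methylbut-1-en-1-yl](dimethyl)alane (not isolated) | C/C(CCO[Si](C)(C)C(C)(C)C)=C\[Al](C)C | intermediate
3 | (2E)-5-{[tert-butyl(dimethyl)silyl]oxy}-3-methylpent-2-en-1-ol | C/C(CCO[Si](C)(C)C(C)(C)C)=C\CO | intermediate
4 | propanoyl chloride | CCC(Cl)=O | starting material
5 | (2E)-5-{[tert-butyl(dimethyl)silyl]oxy}-3-methylpent-2-en-1-yl propanoate | CCC(=O)OC/C=C(\C)CCO[Si](C)(C)C(C)(C)C | intermediate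
6 | boron ketene acetal of 5 carrying the (4R,5R)-1,3-bis{[3,5-bis(trifluoromethyl)phenyl]sulfonyl}-4,5-diphenyl-1,3,2-diazaborolidin-2-yl group on oxygen (enolate geometry not assigned; not isolated) | CC=C(OC/C=C(\C)CCO[Si](C)(C)C(C)(C)C)OB1N(S(=O)(=O)c2cc(cc(c2)C(F)(F)F)C(F)(F)F)[C@H](c2ccccc2)[C@@H](c2ccccc2)N1S(=O)(=O)c1cc(cc(c1)C(F)(F)F)C(F)(F)F | intermediate
7 | (3S)-5-{[tert-butyl(dimethyl)silyl]oxy}-3-ethenyl-2,3-dimethylpentanoic acid (C-2 not specified) | C=C[C@](C)(CCO[Si](C)(C)C(C)(C)C)C(C)C(=O)O | intermediate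
8 | (3R)-5-{[tert-butyl(dimethyl)silyl]oxy}-3-formyl-2,3-dimethylpentanoic acid (open form of its hydroxy lactone; not isolated) | O=C[C@](C)(CCO[Si](C)(C)C(C)(C)C)C(C)C(=O)O | intermediate
9 | (3aR,6aS)-3,3a-dimethyltetrahydrofuro[2,3-b]furan-2(3H)-one (cis-fused, C-3 epimers) | CC1C(=O)O[C@@H]2OCC[C@]12C | intermediate
10 | ethenyl(triphenyl)phosphonium bromide | C=C[P+](c1ccccc1)(c1ccccc1)c1ccccc1.[Br-] | starting material
11 | (3R,3aR,6aS)-3,3a-dimethyl-3-[2-(triphenyl-λ5-phosphanylidene)ethyl]tetrahydrofuro[2,3-b]furan-2(3H)-one (not isolated) | C[C@]1(CC=P(c2ccccc2)(c2ccccc2)c2ccccc2)C(=O)O[C@@H]2OCC[C@]12C | intermediate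
12 | (1R,2S)-2-(2-hydroxyethyl)-1,2-dimethylcyclopent-3-ene-1-carboxylic acid (not isolated) | C[C@]1(CCO)C=CC[C@@]1(C)C(=O)O | intermediate
13 | (4aS,7aR)-4a,7a-dimethyl-4,4a,7,7a-tetrahydrocyclopenta[c]pyran-1(3H)-one | C[C@]12C=CC[C@@]1(C)C(=O)OCC2 | intermediate
14 | (4aR,7aR)-4a,7a-dimethylhexahydrocyclopenta[c]pyran-1(3H)-one | C[C@]12CCC[C@@]1(C)C(=O)OCC2 | intermediate
15 | trimethyl[(2-methylbut-3-yn-2-yl)oxy]silane | C#CC(C)(C)O[Si](C)(C)C | starting material
16 | chlorobis(cyclopentadienyl)[(1E)-3-methyl-3-(trimethylsilyloxy)but-1-en-1-yl]zirconium (not isolated) | C[Si](C)(C)OC(C)(C)/C=C/[Zr](Cl)(C1C=CC=C1)C1C=CC=C1 | intermediate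
17 | {[(3E)-4-iodo-2-methylbut-3-en-2-yl]oxy}(trimethyl)silane | C[Si](C)(C)OC(C)(C)/C=C/I | intermediate
18 | [(1E)-3-methyl-3-(trimethylsilyloxy)but-1-en-1-yl]lithium (not isolated) | C[Si](C)(C)OC(C)(C)/C=C/[Li] | intermediate
19 | (2E)-1-[(1R,2R)-2-(2-hydroxyethyl)-1,2-dimethylcyclopentyl]-4-methyl-4-[(trimethylsilyl)oxy]pent-2-en-1-one | C[C@]1(CCO)CCC[C@@]1(C)C(=O)/C=C/C(C)(C)O[Si](C)(C)C | intermediate
20 | {(1R,2R)-1,2-dimethyl-2-[(2E)-4-methyl-4-(trimethylsilyloxy)pent-2-enoyl]cyclopentyl}acetaldehyde | C[C@]1(CC=O)CCC[C@@]1(C)C(=O)/C=C/C(C)(C)O[Si](C)(C)C | intermediate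
21 | 4-methoxy-2-methylphenol | COc1ccc(O)c(C)c1 | starting material
22 | 2-bromo-4-methoxy-6-methylphenol | COc1cc(C)c(O)c(Br)c1 | intermediate
23 | 1-bromo-2,5-dimethoxy-3-methylbenzene | COc1cc(C)c(OC)c(Br)c1 | intermediate
24 | (2,5-dimethoxy-3-methylphenyl)lithium (not isolated) | [Li]c1cc(OC)cc(C)c1OC | intermediate
25 | 2-(2,5-dimethoxy-3-methylphenyl)ethan-1-ol | COc1cc(C)c(OC)c(CCO)c1 | intermediate
26 | (2,5-dimethoxy-3-methylphenyl)acetaldehyde | COc1cc(C)c(OC)c(CC=O)c1 | intermediate
27 | methyl 2-[bis(2,2,2-trifluoroethoxy)phosphoryl]propanoate | COC(=O)C(C)P(=O)(OCC(F)(F)F)OCC(F)(F)F | starting material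
28 | methyl (2Z)-4-(2,5-dimethoxy-3-methylphenyl)-2-methylbut-2-enoate | COC(=O)/C(C)=C\Cc1cc(OC)cc(C)c1OC | intermediate
29 | (2Z)-4-(2,5-dimethoxy-3-methylphenyl)-2-methylbut-2-en-1-ol | OC/C(C)=C\Cc1cc(OC)cc(C)c1OC | intermediate
30 | 1-[(2Z)-4-chloro-3-methylbut-2-en-1-yl]-2,5-dimethoxy-3-methylbenzene | ClC/C(C)=C\Cc1cc(OC)cc(C)c1OC | intermediate
31 | [(2Z)-4-(2,5-dimethoxy-3-methylphenyl)-2-methylbut-2-en-1-yl]barium chloride (not isolated) | Cl[Ba]C/C(C)=C\Cc1cc(OC)cc(C)c1OC | intermediate
32 | (2E)-1-{(1R,2R)-2-[(4Z)-6-(2,5-dimethoxy-3-methylphenyl)-2-hydroxy-4-methylhex-4-en-1-yl]-1,2-dimethylcyclopentyl}-4-methyl-4-[(trimethylsilyl)oxy]pent-2-en-1-one (carbinol epimers) | COc1cc(C)c(OC)c(C/C=C(/C)CC(O)C[C@@]2(C)CCC[C@@]2(C)C(=O)/C=C/C(C)(C)O[Si](C)(C)C)c1 | intermediate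
33 | (4Z)-6-(2,5-dimethoxy-3-methylphenyl)-1-{(1R,2R)-1,2-dimethyl-2-[(2E)-4-methyl-4-(trimethylsilyloxy)pent-2-enoyl]cyclopentyl}-4-methylhex-4-en-2-one | COc1cc(C)c(OC)c(C/C=C(/C)CC(=O)C[C@@]2(C)CCC[C@@]2(C)C(=O)/C=C/C(C)(C)O[Si](C)(C)C)c1 | intermediate
34 | 2-[(2Z)-6-{(1R,2R)-2-[(2E)-4-hydroxy-4-methylpent-2-enoyl]-1,2-dimethylcyclopentyl}-3-methyl-5-oxohex-2-en-1-yl]-6-methylcyclohexa-2,5-diene-1,4-dione (not isolated) | CC1=CC(=O)C=C(C/C=C(/C)CC(=O)C[C@@]2(C)CCC[C@@]2(C)C(=O)/C=C/C(C)(C)O)C1=O | intermediate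
35 | (4Z)-6-(2,5-dihydroxy-3-methylphenyl)-1-{(1R,2R)-2-[(2E)-4-hydroxy-4-methylpent-2-enoyl]-1,2-dimethylcyclopentyl}-4-methylhex-4-en-2-one | C/C(=C/Cc1cc(O)cc(C)c1O)CC(=O)C[C@@]1(C)CCC[C@@]1(C)C(=O)/C=C/C(C)(C)O | target

Total step count: 19. Longest linear sequence: 11 steps (steps 1–6, 8, 9, 17, 18, 19).

Steps most likely to fail

Step 5 (key step). The conjugate addition may show poor facial selectivity, since attack on the concave face would lead to the trans-dimethyl ring. The ylide may also be hydrolysed before the acetal is opened and the olefination takes place. The fallback separates the two bond formations. From 9, LiN(i-Pr)2 and then allyl bromide should give (3R,3aR,6aS)-3,3a-dimethyl-3-(prop-2-en-1-yl)tetrahydrofuro[2,3-b]furan-2(3H)-one F1, which can be purified from its C-3 epimer. K2CO3 in MeOH followed by methylenetriphenylphosphorane should open the acetal and methylenate the liberated lactol to methyl (2R,3S)-3-ethenyl-5-hydroxy-2,3-dimethyl-2-(prop-2-en-1-yl)pentanoate F2. Ring-closing metathesis with the second-generation Grubbs catalyst should give methyl (1R,2S)-2-(2-hydroxyethyl)-1,2-dimethylcyclopent-3-ene-1-carboxylate F3, and TsOH in toluene should lactonise it to 13, where the route is rejoined.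

Step 3. Enolisation of the ester by the boron reagent may be sluggish, or the discrimination between the enolate faces insufficient, so that the quaternary centre is formed with low enantiomeric purity. The fallback sets out from 5: LiN(i-Pr)2 and Me3SiCl (silyl ketene acetal Ireland–Claisen rearrangement, THF, −78 → 60 °C) should give the racemic acid 5-{[tert-butyl(dimethyl)silyl]oxy}-3-ethenyl-2,3-dimethylpentanoic acid F4. This is resolved by crystallisation of its salt with 1-phenylethylamine (the enantiomer found in a two-run screen to deposit the (3S)-acid), 1-phenylethylammonium (3S)-5-{[tert-butyl(dimethyl)silyl]oxy}-3-ethenyl-2,3-dimethylpentanoate F5, and acidification returns to 7.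

Step 17. The allylbarium species may lose its geometry or react through its substituted γ-carbon (allylic transposition), or it may add to the enone as well. The fallback sets out from 30: sodium benzenesulfinate in DMF should give {[(2Z)-4-(2,5-dimethoxy-3-methylphenyl)-2-methylbut-2-en-1-yl]sulfonyl}benzene F6. Its lithio derivative (n-BuLi, THF, −78 °C) should add through the sulfonyl-bearing carbon to aldehyde 20 to give the β-hydroxy sulfone (2E)-1-{(1R,2R)-2-[(4Z)-6-(2,5-dimethoxy-3-methylphenyl)-2-hydroxy-4-methyl-3-(phenylsulfonyl)hex-4-en-1-yl]-1,2-dimethylcyclopentyl}-4-methyl-4-[(trimethylsilyl)oxy]pent-2-en-1-one F7. Dess–Martin oxidation should give the β-keto sulfone (4Z)-6-(2,5-dimethoxy-3-methylphenyl)-1-{(1R,2R)-1,2-dimethyl-2-[(2E)-4-methyl-4-(trimethylsilyloxy)pent-2-enoyl]cyclopentyl}-4-methyl-3-(phenylsulfonyl)hex-4-en-2-one F8, and reductive desulfonylation with zinc dust and aq NH4Cl in THF rejoins the route at 33.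

Further compounds
F1 | step 5 | (3R,3aR,6aS)-3,3a-dimethyl-3-(prop-2-en-1-yl)tetrahydrofuro[2,3-b]furan-2(3H)-one | C=CC[C@@]1(C)C(=O)O[C@@H]2OCC[C@]12C
F2 | step 5 | methyl (2R,3S)-3-ethenyl-5-hydroxy-2,3-dimethyl-2-(prop-2-en-1-yl)pentanoate | C=CC[C@@](C)(C(=O)OC)[C@](C)(C=C)CCO
F3 | step 5 | methyl (1R,2S)-2-(2-hydroxyethyl)-1,2-dimethylcyclopent-3-ene-1-carboxylate | C[C@]1(CCO)C=CC[C@@]1(C)C(=O)OC
F4 | step 3 | racemic 5-{[tert-butyl(dimethyl)silyl]oxy}-3-ethenyl-2,3-dimethylpentanoic acid | C=CC(C)(CCO[Si](C)(C)C(C)(C)C)C(C)C(=O)O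
F5 | step 3 | 1-phenylethylammonium (3S)-5-{[tert-butyl(dimethyl)silyl]oxy}-3-ethenyl-2,3-dimethylpentanoate (one enantiomer of the amine, its configuration not encoded in the SMILES) | C=C[C@](C)(CCO[Si](C)(C)C(C)(C)C)C(C)C(=O)[O-].CC([NH3+])c1ccccc1
F6 | step 17 | {[(2Z)-4-(2,5-dimethoxy-3-methylphenyl)-2-methylbut-2-en-1-yl]sulfonyl}benzene | O=S(=O)(C/C(C)=C\Cc1cc(OC)cc(C)c1OC)c1ccccc1
F7 | step 17 | (2E)-1-{(1R,2R)-2-[(4Z)-6-(2,5-dimethoxy-3-methylphenyl)-2-hydroxy-4-methyl-3-(phenylsulfonyl)hex-4-en-1-yl]-1,2-dimethylcyclopentyl}-4-methyl-4-[(trimethylsilyl)oxy]pent-2-en-1-one | COc1cc(C)c(OC)c(C/C=C(/C)C(C(O)C[C@@]2(C)CCC[C@@]2(C)C(=O)/C=C/C(C)(C)O[Si](C)(C)C)S(=O)(=O)c2ccccc2)c1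
F8 | step 17 | (4Z)-6-(2,5-dimethoxy-3-methylphenyl)-1-{(1R,2R)-1,2-dimethyl-2-[(2E)-4-methyl-4-(trimethylsilyloxy)pent-2-enoyl]cyclopentyl}-4-methyl-3-(phenylsulfonyl)hex-4-en-2-one | COc1cc(C)c(OC)c(C/C=C(/C)C(C(=O)C[C@@]2(C)CCC[C@@]2(C)C(=O)/C=C/C(C)(C)O[Si](C)(C)C)S(=O)(=O)c2ccccc2)c1
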